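**Retrosynthetic overview**
Target ⇒ (ketal hydrolysis) its 4,5-O-isopropylidene derivative ⇒ (aldol union, C5–C1′ bond) heptadecanal plus the lithium enolate of (4S,5S)-4,5-isopropylidenedioxycyclopent-2-enone. This one step completes the carbon skeleton and sets the fully substituted carbinol C5 and the carbinol C1′ together.
Enabling feature: the cis C4/C5 diol next to the C1 ketone, tied as a dioxolane ring cis-fused to the cyclopentenone ring. C4 stores the chirality while C5 is planar, the five-five fusion lets C5 re-bond only on the face of C4–H, and the dioxolane ring with the C2=C3 alkene blocks β-elimination of O4 (misaligned C4–O bond, antiaromatic cyclopentadienone as the outcome).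
Bicyclic enone ⇒ (oxidation, loss of AcOH) ⇒ (acetonide) ⇒ (anti dihydroxylation) enantiopure cis-4-hydroxycyclopent-2-enyl acetate; heptadecanal ⇒ heptadecan-1-ol.
Rings: the carbocycle is bought; the temporary dioxolane ring is closed in step 2 and opened again in the last step.

Key step: step 5

Remark: the ring is numbered C1 (carbonyl), C2=C3 (alkene), C4 (secondary carbinol), C5 (tertiary carbinol), and the side-chain carbinol is C1′; the enantiopure monoacetate and heptadecan-1-ol are taken as catalogue compounds.

Step 1
Reactants: 1 (1R,4S)-4-hydroxycyclopent-2-en-1-yl acetate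
Product: 2 (1R,2R,3R,4S)-2,3,4-trihydroxycyclopentyl acetate
Conditions: OsO4 (2 mol %), NMO, acetone/H2O, 0 °C to rt
Reagents that add atoms: osmium tetroxide O=[Os](=O)(=O)=O; N-methylmorpholine N-oxide C[N+]1([O-])CCOCC1; water O
Why: Upjohn dihydroxylation: the concerted suprafacial addition of OsO4 should occur on the ring face opposite to the two cis-disposed allylic oxygen substituents, so both new carbinol centres are set together by substrate control, anti to OH and OAc.

Step 2
Reactants: 2 (1R,2R,3R,4S)-2,3,4-trihydroxycyclopentyl acetate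
Product: 3 (3aS,4R,6S,6aR)-6-hydroxy-2,2-dimethyltetrahydro-4H-cyclopenta[d][1,3]dioxol-4-yl acetate
Conditions: 2,2-dimethoxypropane, p-TsOH·H2O (cat.), acetone, rt
Reagents that add atoms: 2,2-dimethoxypropane COC(C)(C)OC
Why: Acid-catalysed transketalisation (acetonide formation): only the cis-vicinal diol can close the five-membered dioxolane ring, the third hydroxyl being trans to its neighbour, and no stereocentre is touched.

Step 3
Reactants: 3 (3aS,4R,6S,6aR)-6-hydroxy-2,2-dimethyltetrahydro-4H-cyclopenta[d][1,3]dioxol-4-yl acetate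
Product: 5 (3aS,6aS)-2,2-dimethyl-3a,6a-dihydro-4H-cyclopenta[d][1,3]dioxol-4-one, via β-acetoxy ketone 4 (not isolated)
Conditions: Dess–Martin periodinane, CH2Cl2, 0 °C to rt; then Et3N (excess), 0 °C to rt
Reagents that add atoms: none
Why: Dess–Martin oxidation followed by E1cB elimination: the new ketone acidifies the ring CH2, whose enolate expels the β-acetate, whereas the ketal oxygen on the other side is held out of alignment by the cis-fused dioxolane, so both oxygen-bearing stereocentres are kept.

Step 4
Reactants: 6 heptadecan-1-ol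
Product: 7 heptadecanal
Conditions: TEMPO (2,2,6,6-tetramethylpiperidine-1-oxyl, 10 mol %), PhI(OAc)2, CH2Cl2, rt
Reagents that add atoms: none
Why: Oxoammonium (TEMPO/PhI(OAc)2) oxidation of a primary alcohol, which stops at the aldehyde under anhydrous conditions, and no stereocentre is involved.

Step 5
Reactants: 5 (3aS,6aS)-2,2-dimethyl-3a,6a-dihydro-4H-cyclopenta[d][1,3]dioxol-4-one; 7 heptadecanal
Product: 10 (3aS,6aS)-3a-[(1S)-1-hydroxyheptadecyl]-2,2-dimethyl-3a,6a-dihydro-4H-cyclopenta[d][1,3]dioxol-4-one, via lithium enolate 8 (not isolated), via lithium aldolate 9 (not isolated)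
Conditions: LDA (1.1 equiv), THF, −78 °C, slow addition of 5; then 7 in THF, −78 °C; AcOH, −78 °C
Reagents that add atoms: none
Why: LDA removes the only α-hydrogen, C5–H, to give the cross-conjugated lithium enolate 8 (C1=C5, C5 now planar), which adds to the aldehyde carbon of 7 through a closed lithium-bridged six-membered Zimmerman–Traxler chair to give aldolate 9, protonated cold to 10. The closest known reaction types are the α′-aldol additions of lithium enolates of 4-oxygenated cyclopent-2-enones to aliphatic aldehydes and the aldol and alkylation reactions of acetonide-bridged α,β-dioxygenated enolates, so this is a directed aldol addition with self-regeneration of the C5 stereocentre. No ring is closed in this step. C5 is controlled by C4 through the dioxolane ring: a five-five ring fusion can only be cis, and the C4–O bond together with the CMe2 group shields the upper face, so the new C5–C1′ bond must form on the face of C4–H and O5 returns cis to O4 (5S). C1′ is controlled by the ring-locked enolate geometry (enolate oxygen cis to O5 and trans to C4) with the hexadecyl chain equatorial and pointing away from the bicycle in the chair, which places the new hydroxyl anti to C4 and syn to O5 along the C1–C5–C1′ backbone, that is (1S). The step needs α′- rather than γ-deprotonation (secured by the kinetic base at −78 °C), survival of the β-oxygenated enolate (secured because the dioxolane holds the C4–O bond near the nodal plane of the enolate and because its loss would create an antiaromatic cyclopentadienone with the C2=C3 alkene) and aldol rather than Michael self-addition (secured by complete enolisation before 7 is added).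

Step 6
Reactants: 10 (3aS,6aS)-3a-[(1S)-1-hydroxyheptadecyl]-2,2-dimethyl-3a,6a-dihydro-4H-cyclopenta[d][1,3]dioxol-4-one
Product: 11 (4S,5S)-4,5-dihydroxy-5-[(1S)-1-hydroxyheptadecyl]cyclopent-2-en-1-one
Conditions: TFA/H2O (9:1), CH2Cl2, 0 °C to rt
Reagents that add atoms: none
Why: Acid-catalysed ketal hydrolysis: protonation and loss of acetone free the cis-4,5-diol, while the quaternary C5, the allylic C4 and C1′ are not epimerisable under acid and the base-sensitive β-hydroxy ketone is never exposed to base.

**Compound list**
1 | (1R,4S)-4-hydroxycyclopent-2-en-1-yl acetate (cis; acetoxy carbon R, carbinol carbon S) | O[C@@H]1C=C[C@H](OC(C)=O)C1 | starting material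
2 | (1R,2R,3R,4S)-2,3,4-trihydroxycyclopentyl acetate (new cis-diol on the face opposite to OH and OAc) | CC(=O)O[C@@H]1C[C@H](O)[C@@H](O)[C@H]1O | intermediate
3 | (3aS,4R,6S,6aR)-6-hydroxy-2,2-dimethyltetrahydro-4H-cyclopenta[d][1,3]dioxol-4-yl acetate | CC(=O)O[C@@H]1C[C@H](O)[C@H]2OC(C)(C)O[C@@H]12 | intermediate
4 | (3aS,4R,6aS)-2,2-dimethyl-6-oxotetrahydro-4H-cyclopenta[d][1,3]dioxol-4-yl acetate (β-acetoxy ketone) | CC(=O)O[C@@H]1CC(=O)[C@H]2OC(C)(C)O[C@@H]12 | intermediate
5 | (3aS,6aS)-2,2-dimethyl-3a,6a-dihydro-4H-cyclopenta[d][1,3]dioxol-4-one, the (4S,5S)-4,5-isopropylidenedioxycyclopent-2-enone | CC1(C)O[C@H]2C=CC(=O)[C@H]2O1 | intermediate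
6 | heptadecan-1-ol | CCCCCCCCCCCCCCCCCO | starting material
7 | heptadecanal | CCCCCCCCCCCCCCCCC=O | intermediate
8 | lithium enolate of 5 (C1=C5 enolate, C4 still S) | [Li+].[O-]C1=C2OC(C)(C)O[C@H]2C=C1 | intermediate
9 | lithium aldolate of 10 | [Li+].CCCCCCCCCCCCCCCC[C@H]([O-])[C@]12OC(C)(C)O[C@H]1C=CC2=O | intermediate
10 | (3aS,6aS)-3a-[(1S)-1-hydroxyheptadecyl]-2,2-dimethyl-3a,6a-dihydro-4H-cyclopenta[d][1,3]dioxol-4-one | CCCCCCCCCCCCCCCC[C@H](O)[C@]12OC(C)(C)O[C@H]1C=CC2=O | intermediate
11 | (4S,5S)-4,5-dihydroxy-5-[(1S)-1-hydroxyheptadecyl]cyclopent-2-en-1-one | CCCCCCCCCCCCCCCC[C@H](O)[C@@]1(O)C(=O)C=C[C@@H]1O | target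

Total step count: 6
Longest linear sequence: 5 steps (1 → 2 → 3 → 5 → 10 → 11; step 4 runs in parallel)

**Steps most likely to fail**

Step 5. Simple diastereoselection at C1′ in the lithium chair may be weak. Enolate 8 may also decay before the aldehyde is captured, by Michael self-addition or by loss of the C4 oxygen. The fallback sets out from 7 and comes back at 11: the C5–C1′ bond is first made as an alkene and both oxygens are delivered afterwards.
- Commercial (R)-4-(tert-butyldimethylsilyloxy)cyclopent-2-en-1-one (O=C1C=C[C@H](O[Si](C)(C)C(C)(C)C)C1) is deprotonated with LDA (THF, −78 °C) and added to 7 to give the trans aldol adduct F1, whose carbinol configuration is of no consequence.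
- Mesylation (MsCl, Et3N, CH2Cl2) gives the mesylate F2, and elimination with DBU gives the (E)-alkylidene silyl ether F3.
- Aqueous HF in MeCN frees the hydroxy dienone F4.
- Hydrogen-bond-directed dihydroxylation (catalytic OsO4, Me3NO·2H2O, CH2Cl2) should then attack the more electron-rich trisubstituted exocyclic alkene on the face of the C4 hydroxyl and give 11.
- Syn addition to the E alkene translates into the (5S,1′S) pair.

Step 6. The ketal is deactivated by the neighbouring carbonyl and may need forcing acid. That opens the way to ketal migration onto the side-chain hydroxyl, dehydration or an α-ketol shift. The fallback sets out from 5 and comes back at 11: the acid step is moved ahead of the union, where nothing fragile is present, and the last step becomes a fluoride desilylation.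
- Hydrolysis of 5 (TFA/H2O) gives the cis-diol F5, and TESOTf/2,6-lutidine gives the bis(triethylsilyl) ether F6.
- LDA-mediated aldol addition to 7 as in step 5, now with the C4 silyloxy group shielding the upper face, gives the silylated aldol adduct F7.
- HF·pyridine (THF, 0 °C) gives 11.

Step 1. Enantiomeric purity may erode through 1,3-acetyl migration between the two cis-disposed oxygens in the mildly basic medium, since the migrated material belongs to the enantiomeric series. Facial selectivity may also be incomplete. The fallback sets out from 1 and comes back at 3: the free hydroxyl is capped before the oxidation.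
- TBSCl/imidazole (DMF) gives the silyl ether F8, and OsO4/NMO gives the silylated diol F9.
- 2,2-Dimethoxypropane/p-TsOH gives the silylated acetonide F10.
- Non-basic desilylation with HF·pyridine (THF) gives 3.

**Further compounds**
F1 | step 5 | (4S,5R)-4-(tert-butyldimethylsilyloxy)-5-(1-hydroxyheptadecyl)cyclopent-2-en-1-one (carbinol epimers) | CCCCCCCCCCCCCCCCC(O)[C@H]1C(=O)C=C[C@@H]1O[Si](C)(C)C(C)(C)C
F2 | step 5 | methanesulfonate of F1 | CCCCCCCCCCCCCCCCC(OS(C)(=O)=O)[C@H]1C(=O)C=C[C@@H]1O[Si](C)(C)C(C)(C)C
F3 | step 5 | (4S,5E)-4-(tert-butyldimethylsilyloxy)-5-heptadecylidenecyclopent-2-en-1-one | CCCCCCCCCCCCCCCC/C=C1/C(=O)C=C[C@@H]1O[Si](C)(C)C(C)(C)C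
F4 | step 5 | (4S,5E)-5-heptadecylidene-4-hydroxycyclopent-2-en-1-one | CCCCCCCCCCCCCCCC/C=C1/C(=O)C=C[C@@H]1O
F5 | step 6 | (4S,5S)-4,5-dihydroxycyclopent-2-en-1-one | O[C@H]1C=CC(=O)[C@H]1O
F6 | step 6 | (4S,5S)-4,5-bis(triethylsilyloxy)cyclopent-2-en-1-one | CC[Si](CC)(CC)O[C@H]1C=CC(=O)[C@H]1O[Si](CC)(CC)CC
F7 | step 6 | (4S,5S)-5-[(1S)-1-hydroxyheptadecyl]-4,5-bis(triethylsilyloxy)cyclopent-2-en-1-one | CCCCCCCCCCCCCCCC[C@H](O)[C@@]1(O[Si](CC)(CC)CC)C(=O)C=C[C@@H]1O[Si](CC)(CC)CC
F8 | step 1 | (1R,4S)-4-(tert-butyldimethylsilyloxy)cyclopent-2-en-1-yl acetate | CC(C)(C)[Si](C)(C)O[C@@H]1C=C[C@H](OC(C)=O)C1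
F9 | step 1 | tert-butyldimethylsilyl ether of 2 at the hydroxyl trans to the cis-diol | CC(=O)O[C@@H]1C[C@H](O[Si](C)(C)C(C)(C)C)[C@@H](O)[C@H]1O
F10 | step 1 | tert-butyldimethylsilyl ether of 3 | CC(=O)O[C@@H]1C[C@H](O[Si](C)(C)C(C)(C)C)[C@H]2OC(C)(C)O[C@@H]12
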